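**Retrosynthetic overview**

- The target's 8'-ester is cut to the (S)-monomethyl ester of 3-hydroxy-3-methylglutaric acid (enzymatic desymmetrisation), and the C3–C4 bond of the dienoic acid to an (E)-vinylstannane (from a C1' ethynyl group) plus (Z)-3-iodobut-2-enoic acid.
- Feature the plan rests on: in ring A the carbinol C1' and the quaternary C6' (bearing C8'H2–O and the C9' methyl) are neighbours. If C8'–O is the Baeyer–Villiger product of an acetonyl group on C6' and C5'–C6' is cut, ring A unfolds to a prochiral C1' carbinol with two identical (Z)-4-oxopent-2-en-2-yl arms.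
- C5'–C6' is formed by an enantiotopic-arm-selective intramolecular Michael addition (chiral primary amine plus acid), which closes ring A and sets C1' and C6' together.
- The bis-enone comes from methyl 3-(trimethylsilyl)propiolate and two but-3-yn-2-ol-derived acetylides, via the bis-ynone and a double Me2CuLi addition.
- Ring order: ring A, the only carbocycle, in step 7; a dioxolane on C4' is a temporary protecting ring (steps 9 to 17).

Key step: step 7

Numbering: abscisic acid numbering is used (ring C1'–C6'; C7' = methyl on C2'; C8' = oxygenated carbon on C6'; C9' = methyl on C6'; side chain C1–C5).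

Assumption: which pseudo-enantiomer of the cinchona-derived primary amine gives the required enantiomer of the key-step product cannot be predicted with confidence for this new substrate class. The quinine-derived amine is written; the quinidine-derived one would replace it if the sense of induction proved opposite.

**Route**

Step 1
Reactants: 1 but-3-yn-2-ol (racemic)
Product: 2 triethyl(but-3-yn-2-yloxy)silane
Conditions: TESCl, imidazole, CH2Cl2, 0 °C → rt
Reagents that add atoms: chlorotriethylsilane, CC[Si](Cl)(CC)CC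
Why: Standard O-silylation of a secondary alcohol gives a triethylsilyl ether that tolerates acetylide chemistry and can later be removed beside a tertiary tert-butyldimethylsilyl ether; the carbinol centre is racemic and is erased in step 5.

Step 2
Reactants: 2 triethyl(but-3-yn-2-yloxy)silane; 3 methyl 3-(trimethylsilyl)propiolate
Product: 6 2,8-bis[(triethylsilyl)oxy]-5-[(trimethylsilyl)ethynyl]nona-3,6-diyn-5-ol, via lithium acetylide 4 (not isolated), via diynyl ketone 5 (not isolated)
Conditions: 2 (2.2 equiv), n-BuLi (2.2 equiv), THF, −78 °C; then 3 (1.0 equiv), −78 → 0 °C; H2O quench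
Reagents that add atoms: none
Why: Double 1,2-addition of a lithium acetylide to an ester should proceed because the intermediate ynone is more electrophilic than the ester and the C-silyl group blocks conjugate attack on the propiolate; 6 forms as a mixture of diastereomers at the two remote carbinol carbons, which is irrelevant.

Step 3
Reactants: 6 2,8-bis[(triethylsilyl)oxy]-5-[(trimethylsilyl)ethynyl]nona-3,6-diyn-5-ol
Product: 7 5-[(tert-butyldimethylsilyl)oxy]-2,8-bis[(triethylsilyl)oxy]-5-[(trimethylsilyl)ethynyl]nona-3,6-diyne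
Conditions: TBSOTf, 2,6-lutidine, CH2Cl2, −78 → 0 °C
Reagents that add atoms: tert-butyldimethylsilyl trifluoromethanesulfonate, CC(C)(C)[Si](C)(C)OS(=O)(=O)C(F)(F)F
Why: Silyl triflate silylation of a tertiary alcohol should be fast here because a carbinol flanked by three linear alkynes is sterically open.

Step 4
Reactants: 7 5-[(tert-butyldimethylsilyl)oxy]-2,8-bis[(triethylsilyl)oxy]-5-[(trimethylsilyl)ethynyl]nona-3,6-diyne
Product: 8 5-[(tert-butyldimethylsilyl)oxy]-5-[(trimethylsilyl)ethynyl]nona-3,6-diyne-2,8-diol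
Conditions: PPTS, MeOH, 0 °C → rt
Reagents that add atoms: none
Why: Acid-catalysed methanolysis cleaves the unhindered secondary triethylsilyl ethers much faster than the tertiary tert-butyldimethylsilyl ether and leaves the C-silyl alkyne intact (selective silyl ether solvolysis).

Step 5
Reactants: 8 5-[(tert-butyldimethylsilyl)oxy]-5-[(trimethylsilyl)ethynyl]nona-3,6-diyne-2,8-diol
Product: 9 5-[(tert-butyldimethylsilyl)oxy]-5-[(trimethylsilyl)ethynyl]nona-3,6-diyne-2,8-dione
Conditions: Dess–Martin periodinane, CH2Cl2, 0 °C → rt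
Reagents that add atoms: none
Why: Dess–Martin oxidation of secondary propargylic alcohols gives the ynones under nearly neutral conditions and converts the diastereomer mixture into a single achiral bis-ynone.

Step 6
Reactants: 9 5-[(tert-butyldimethylsilyl)oxy]-5-[(trimethylsilyl)ethynyl]nona-3,6-diyne-2,8-dione
Product: 10 (3Z,6Z)-5-[(tert-butyldimethylsilyl)oxy]-4,6-dimethyl-5-[(trimethylsilyl)ethynyl]nona-3,6-diene-2,8-dione
Conditions: Me2CuLi (from MeLi and CuI, 2.6 equiv), THF, −78 °C; sat. aq NH4Cl at −78 °C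
Reagents that add atoms: methyllithium, [Li]C (delivered as lithium dimethylcuprate, [Li+].C[Cu-]C, formed with CuI)
Why: Conjugate addition (syn-carbocupration) of a Gilman cuprate to each ynone puts methyl on the β-carbon and, after cold protonation with retention, hydrogen cis to that methyl, so each acetyl group ends cis to C5 (Z); kinetic protonation of any allenolate would also occur away from the bulky C5 substituent and lead to the same isomer.

Step 7
Reactants: 10 (3Z,6Z)-5-[(tert-butyldimethylsilyl)oxy]-4,6-dimethyl-5-[(trimethylsilyl)ethynyl]nona-3,6-diene-2,8-dione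
Product: 11 (4S,5R)-4-[(tert-butyldimethylsilyl)oxy]-3,5-dimethyl-5-(2-oxopropyl)-4-[(trimethylsilyl)ethynyl]cyclohex-2-en-1-one (acetonyl cis to the alkyne)
Conditions: 9-amino-9-deoxy-epi-quinine (20 mol %), 2-fluorobenzoic acid (40 mol %), toluene, 0 °C → rt, dark
Reagents that add atoms: none
Why: Proposed new method: the primary amine condenses reversibly with either methyl ketone, the iminium ion tautomerises to a cross-conjugated 2-aminodiene, and its terminal carbon (C5') adds to the β-carbon (C6') of the other enone, which is activated by hydrogen bonding to the protonated quinuclidine, before hydrolysis returns the catalyst and leaves the former acceptor as the acetonyl group on C6'; the closest known reactions are chiral primary-amine-catalysed intramolecular Michael additions of ketones to enones, including desymmetrisations of prochiral dienones, and Robinson-type closures that build quaternary carbons, none of them on an acyclic bis-enone carbinol with a β,β-disubstituted acceptor. Ring A closes in a 6-exo-trig mode, for which the (Z)-geometry of the donor arm is a geometric prerequisite because only then can C5' reach C6'. Since both arms are the same, regiochemistry is not an issue: whichever arm becomes the nucleophile, the same connectivity results, and the linear dienamine could only close a four-membered ring. The absolute configuration of C1' and C6' together depends on which enantiotopic arm the catalyst turns into the donor in the C–C bond-forming transition state (catalyst control). The C1'/C6' relationship is substrate-controlled: in the (Z)-acceptor the acetyl group on C8' points back towards C1', and minimising A1,3 strain should put the linear alkynyl group rather than the silyloxy group next to it, which translates into acetonyl cis to alkynyl and the C9' methyl cis to the silyloxy group. The step therefore needs enantiotopic-group selectivity from the catalyst and diastereoselectivity from allylic strain, and it should be stopped before the acetonyl ketone can add to C2' in a second Michael closure that would erase chirality.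

Step 8
Reactants: 11 (4S,5R)-4-[(tert-butyldimethylsilyl)oxy]-3,5-dimethyl-5-(2-oxopropyl)-4-[(trimethylsilyl)ethynyl]cyclohex-2-en-1-one
Product: 12 {(1S,2R)-2-[(tert-butyldimethylsilyl)oxy]-1,3-dimethyl-5-oxo-2-[(trimethylsilyl)ethynyl]cyclohex-3-en-1-yl}methyl acetate
Conditions: CF3CO3H (from (CF3CO)2O and urea–H2O2), Na2HPO4, CH2Cl2, 0 °C
Reagents that add atoms: trifluoroperacetic acid, OOC(=O)C(F)(F)F
Why: In this Baeyer–Villiger oxidation the saturated methyl ketone should form the Criegee adduct faster than the conjugated ring ketone, and the primary carbon C8' migrates in preference to methyl, giving the 8'-acetate without touching C1' or C6'.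

Step 9
Reactants: 12 {(1S,2R)-2-[(tert-butyldimethylsilyl)oxy]-1,3-dimethyl-5-oxo-2-[(trimethylsilyl)ethynyl]cyclohex-3-en-1-yl}methyl acetate
Product: 13 {(8R,9S)-8-[(tert-butyldimethylsilyl)oxy]-7,9-dimethyl-8-[(trimethylsilyl)ethynyl]-1,4-dioxaspiro[4.5]dec-6-en-9-yl}methyl acetate
Conditions: TMSOCH2CH2OTMS, TMSOTf (5 mol %), CH2Cl2, −78 → −20 °C; pyridine quench
Reagents that add atoms: 1,2-bis(trimethylsilyloxy)ethane, C[Si](C)(C)OCCO[Si](C)(C)C
Why: Noyori ketalisation under aprotic, cold conditions should protect the C4' enone without moving the C2'=C3' double bond, which is needed because a free 8'-hydroxyl would otherwise add to C2' of the enone (the closure that turns 8'-hydroxyabscisic acid into phaseic acid).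

Step 10
Reactants: 13 {(8R,9S)-8-[(tert-butyldimethylsilyl)oxy]-7,9-dimethyl-8-[(trimethylsilyl)ethynyl]-1,4-dioxaspiro[4.5]dec-6-en-9-yl}methyl acetate
Product: 15 (8R,9S)-8-ethynyl-9-(hydroxymethyl)-7,9-dimethyl-1,4-dioxaspiro[4.5]dec-6-en-8-ol, via hydroxy alkyne acetate 14 (not isolated)
Conditions: TBAF (3 equiv), THF, 0 → 50 °C; then K2CO3, MeOH, rt
Reagents that add atoms: none
Why: Fluoride cleaves both the O–Si and the C(sp)–Si bonds, and carbonate-catalysed transesterification with methanol then removes the acetate; with the enone masked the liberated 8'-hydroxyl has no Michael acceptor to attack.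

Step 11
Reactants: 16 3-hydroxy-3-methylglutaric acid
Product: 17 dimethyl 3-hydroxy-3-methylglutarate
Conditions: MeOH, Amberlyst 15 (H+ form), rt → 40 °C
Reagents that add atoms: methanol, CO
Why: Fischer esterification under mild acid should esterify both carboxyl groups without dehydrating the tertiary β-hydroxy diacid.

Step 12
Reactants: 17 dimethyl 3-hydroxy-3-methylglutarate
Product: 18 (3S)-3-hydroxy-5-methoxy-3-methyl-5-oxopentanoic acid
Conditions: pig liver esterase, aq. phosphate buffer pH 7, 0–5 °C; then acidify to pH 3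
Reagents that add atoms: water, O
Why: Enzymatic desymmetrisation of the prochiral diester by enantiotopic-group-selective hydrolysis should give the (S)-half-ester, which sets the glutarate stereocentre (enantiomeric purity to be upgraded through a crystalline amine salt if required).

Step 13
Reactants: 15 (8R,9S)-8-ethynyl-9-(hydroxymethyl)-7,9-dimethyl-1,4-dioxaspiro[4.5]dec-6-en-8-ol; 18 (3S)-3-hydroxy-5-methoxy-3-methyl-5-oxopentanoic acid
Product: 19 1-{[(8R,9S)-8-ethynyl-8-hydroxy-7,9-dimethyl-1,4-dioxaspiro[4.5]dec-6-en-9-yl]methyl} 5-methyl (3R)-3-hydroxy-3-methylpentanedioate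
Conditions: DCC, DMAP (0.2 equiv), CH2Cl2, 0 °C → rt
Reagents that add atoms: none
Why: Steglich esterification should acylate the primary 8'-hydroxyl selectively because the C1' hydroxyl and the glutarate hydroxyl are tertiary; the glutarate stereocentre is not involved (its descriptor changes from S to R only through the priority rules).

Step 14
Reactants: 19 1-{[(8R,9S)-8-ethynyl-8-hydroxy-7,9-dimethyl-1,4-dioxaspiro[4.5]dec-6-en-9-yl]methyl} 5-methyl (3R)-3-hydroxy-3-methylpentanedioate
Product: 20 1-{[(8R,9S)-8-hydroxy-7,9-dimethyl-8-[(E)-2-(tributylstannyl)ethenyl]-1,4-dioxaspiro[4.5]dec-6-en-9-yl]methyl} 5-methyl (3R)-3-hydroxy-3-methylpentanedioate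
Conditions: Bu3SnH, PdCl2(PPh3)2 (3 mol %), THF, 0 °C → rt
Reagents that add atoms: tributyltin hydride, CCCC[SnH](CCCC)CCCC
Why: Palladium-catalysed hydrostannation is a syn addition, and the fully substituted, crowded propargylic carbon should direct tin to the terminal carbon, giving the (E)-vinylstannane.

Step 15
Reactants: 21 but-2-ynoic acid
Product: 22 (Z)-3-iodobut-2-enoic acid
Conditions: NaI, AcOH, 110 °C
Reagents that add atoms: sodium iodide, [Na+].[I-]
Why: Hydroiodination of the ynoic acid (conjugate addition of iodide, then protonation; net anti addition of HI) gives the (Z)-β-iodo acid.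

Step 16
Reactants: 20 1-{[(8R,9S)-8-hydroxy-7,9-dimethyl-8-[(E)-2-(tributylstannyl)ethenyl]-1,4-dioxaspiro[4.5]dec-6-en-9-yl]methyl} 5-methyl (3R)-3-hydroxy-3-methylpentanedioate; 22 (Z)-3-iodobut-2-enoic acid
Product: 23 (2Z,4E)-5-[(8R,9S)-8-hydroxy-9-({[(3R)-3-hydroxy-5-methoxy-3-methyl-5-oxopentanoyl]oxy}methyl)-7,9-dimethyl-1,4-dioxaspiro[4.5]dec-6-en-8-yl]-3-methylpenta-2,4-dienoic acid
Conditions: PdCl2(MeCN)2 (5 mol %), DMF, rt, dark
Reagents that add atoms: none
Why: Stille coupling proceeds with retention at both alkenyl carbons and so should give the (2Z,4E)-dienoic acid directly; using the free iodo acid avoids a final saponification that the two other esters would not survive.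

Step 17
Reactants: 23 (2Z,4E)-5-[(8R,9S)-8-hydroxy-9-({[(3R)-3-hydroxy-5-methoxy-3-methyl-5-oxopentanoyl]oxy}methyl)-7,9-dimethyl-1,4-dioxaspiro[4.5]dec-6-en-8-yl]-3-methylpenta-2,4-dienoic acid
Product: 24 (2Z,4E)-5-[(1R,6S)-1-hydroxy-6-({[(3R)-3-hydroxy-5-methoxy-3-methyl-5-oxopentanoyl]oxy}methyl)-2,6-dimethyl-4-oxocyclohex-2-en-1-yl]-3-methylpenta-2,4-dienoic acid (CNP0274837.1)
Conditions: 1 M aq HCl, THF, 0 °C → rt
Reagents that add atoms: water, O
Why: Acid-catalysed hydrolysis of the allylic dioxolane releases the C4' enone under conditions that abscisic-acid-type tertiary carbinols, the esters and the β-hydroxy ester should tolerate; the 8'-oxygen is now acylated and cannot add to C2'.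

**Compound list**

1 | but-3-yn-2-ol (racemic) | CC(O)C#C | starting material
2 | triethyl(but-3-yn-2-yloxy)silane | CC(O[Si](CC)(CC)CC)C#C | intermediate
3 | methyl 3-(trimethylsilyl)propiolate | COC(=O)C#C[Si](C)(C)C | starting material
4 | lithium 3-[(triethylsilyl)oxy]but-1-yn-1-ide | [Li]C#CC(C)O[Si](CC)(CC)CC | intermediate
5 | 6-[(triethylsilyl)oxy]-1-(trimethylsilyl)hepta-1,4-diyn-3-one | CC(O[Si](CC)(CC)CC)C#CC(=O)C#C[Si](C)(C)C | intermediate
6 | 2,8-bis[(triethylsilyl)oxy]-5-[(trimethylsilyl)ethynyl]nona-3,6-diyn-5-ol | CC(O[Si](CC)(CC)CC)C#CC(O)(C#C[Si](C)(C)C)C#CC(C)O[Si](CC)(CC)CC | intermediate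
7 | 5-[(tert-butyldimethylsilyl)oxy]-2,8-bis[(triethylsilyl)oxy]-5-[(trimethylsilyl)ethynyl]nona-3,6-diyne | CC(O[Si](CC)(CC)CC)C#CC(O[Si](C)(C)C(C)(C)C)(C#C[Si](C)(C)C)C#CC(C)O[Si](CC)(CC)CC | intermediate
8 | 5-[(tert-butyldimethylsilyl)oxy]-5-[(trimethylsilyl)ethynyl]nona-3,6-diyne-2,8-diol | CC(O)C#CC(O[Si](C)(C)C(C)(C)C)(C#C[Si](C)(C)C)C#CC(C)O | intermediate
9 | 5-[(tert-butyldimethylsilyl)oxy]-5-[(trimethylsilyl)ethynyl]nona-3,6-diyne-2,8-dione | CC(=O)C#CC(O[Si](C)(C)C(C)(C)C)(C#C[Si](C)(C)C)C#CC(C)=O | intermediate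
10 | (3Z,6Z)-5-[(tert-butyldimethylsilyl)oxy]-4,6-dimethyl-5-[(trimethylsilyl)ethynyl]nona-3,6-diene-2,8-dione | CC(=O)/C=C(C)\C(O[Si](C)(C)C(C)(C)C)(C#C[Si](C)(C)C)/C(C)=C\C(C)=O | intermediate
11 | (4S,5R)-4-[(tert-butyldimethylsilyl)oxy]-3,5-dimethyl-5-(2-oxopropyl)-4-[(trimethylsilyl)ethynyl]cyclohex-2-en-1-one | CC(=O)C[C@]1(C)CC(=O)C=C(C)[C@]1(O[Si](C)(C)C(C)(C)C)C#C[Si](C)(C)C | intermediate
12 | {(1S,2R)-2-[(tert-butyldimethylsilyl)oxy]-1,3-dimethyl-5-oxo-2-[(trimethylsilyl)ethynyl]cyclohex-3-en-1-yl}methyl acetate | CC(=O)OC[C@]1(C)CC(=O)C=C(C)[C@]1(O[Si](C)(C)C(C)(C)C)C#C[Si](C)(C)C | intermediate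
13 | {(8R,9S)-8-[(tert-butyldimethylsilyl)oxy]-7,9-dimethyl-8-[(trimethylsilyl)ethynyl]-1,4-dioxaspiro[4.5]dec-6-en-9-yl}methyl acetate | CC(=O)OC[C@]1(C)CC2(OCCO2)C=C(C)[C@]1(O[Si](C)(C)C(C)(C)C)C#C[Si](C)(C)C | intermediate
14 | [(8R,9S)-8-ethynyl-8-hydroxy-7,9-dimethyl-1,4-dioxaspiro[4.5]dec-6-en-9-yl]methyl acetate | CC(=O)OC[C@]1(C)CC2(OCCO2)C=C(C)[C@]1(O)C#C | intermediate
15 | (8R,9S)-8-ethynyl-9-(hydroxymethyl)-7,9-dimethyl-1,4-dioxaspiro[4.5]dec-6-en-8-ol | OC[C@]1(C)CC2(OCCO2)C=C(C)[C@]1(O)C#C | intermediate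
16 | 3-hydroxy-3-methylglutaric acid | CC(O)(CC(=O)O)CC(=O)O | starting material
17 | dimethyl 3-hydroxy-3-methylglutarate | COC(=O)CC(C)(O)CC(=O)OC | intermediate
18 | (3S)-3-hydroxy-5-methoxy-3-methyl-5-oxopentanoic acid | COC(=O)C[C@@](C)(O)CC(=O)O | intermediate
19 | 1-{[(8R,9S)-8-ethynyl-8-hydroxy-7,9-dimethyl-1,4-dioxaspiro[4.5]dec-6-en-9-yl]methyl} 5-methyl (3R)-3-hydroxy-3-methylpentanedioate | COC(=O)C[C@@](C)(O)CC(=O)OC[C@]1(C)CC2(OCCO2)C=C(C)[C@]1(O)C#C | intermediate
20 | 1-{[(8R,9S)-8-hydroxy-7,9-dimethyl-8-[(E)-2-(tributylstannyl)ethenyl]-1,4-dioxaspiro[4.5]dec-6-en-9-yl]methyl} 5-methyl (3R)-3-hydroxy-3-methylpentanedioate | COC(=O)C[C@@](C)(O)CC(=O)OC[C@]1(C)CC2(OCCO2)C=C(C)[C@]1(O)/C=C/[Sn](CCCC)(CCCC)CCCC | intermediate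
21 | but-2-ynoic acid | CC#CC(=O)O | starting material
22 | (Z)-3-iodobut-2-enoic acid | C/C(I)=C/C(=O)O | intermediate
23 | (2Z,4E)-5-[(8R,9S)-8-hydroxy-9-({[(3R)-3-hydroxy-5-methoxy-3-methyl-5-oxopentanoyl]oxy}methyl)-7,9-dimethyl-1,4-dioxaspiro[4.5]dec-6-en-8-yl]-3-methylpenta-2,4-dienoic acid | COC(=O)C[C@@](C)(O)CC(=O)OC[C@]1(C)CC2(OCCO2)C=C(C)[C@]1(O)/C=C/C(C)=C\C(=O)O | intermediate
24 | (2Z,4E)-5-[(1R,6S)-1-hydroxy-6-({[(3R)-3-hydroxy-5-methoxy-3-methyl-5-oxopentanoyl]oxy}methyl)-2,6-dimethyl-4-oxocyclohex-2-en-1-yl]-3-methylpenta-2,4-dienoic acid | COC(=O)C[C@@](C)(O)CC(=O)OC[C@]1(C)CC(=O)C=C(C)[C@]1(O)/C=C/C(C)=C\C(=O)O | target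

**Step count and risks**

Total steps: 17. Longest linear sequence: 14 (steps 1–10, 13, 14, 16, 17); steps 11, 12 and 15 are side branches.

Steps most likely to fail:

1. Step 7 (proposed new method).
 - What may go wrong: the hindered β,β-disubstituted acceptor may not be attacked at a useful rate; the catalyst may discriminate poorly between the enantiotopic arms; allylic-strain control of the C1'/C6' relationship may be weak, especially if the acceptor alkene isomerises to E; retro-Michael opening may erode selectivity; a second Michael closure of the acetonyl ketone onto C2' may give an achiral bicyclo[3.3.1]nonanedione.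
 - Fallback, known chemistry, from 10 back to 11: the kinetic cross-conjugated lithium dienolate of one methyl ketone (LiN(SiMe3)2, 1.0 equiv, THF, −78 °C) is allowed to close by anionic intramolecular Michael addition on warming to −20 °C. This gives racemic material, 11 together with its mirror image ent-11 F1. Preparative chromatography on a chiral stationary phase separates the two and returns the route to 11.

2. Step 6.
 - What may go wrong: alkene geometry may be lost through the allenolate; the second addition may be incomplete; the strained (Z)-enones may isomerise during work-up or storage.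
 - Fallback, from 3 back to 10, with the geometry fixed before the carbinol is assembled: commercial pent-3-yn-2-ol (CC#CC(C)O) undergoes hydroxyl-directed trans-hydroalumination and iodination (NaAlH2(OCH2CH2OMe)2, then I2) to give (Z)-4-iodopent-3-en-2-ol F2. Silylation (TESCl, imidazole) gives its triethylsilyl ether F3. Iodine–lithium exchange (t-BuLi, Et2O, −78 °C, retention) and addition of two equivalents of the vinyllithium to ester 3 gives the bis-alkenyl carbinol F4. This is silylated (TBSOTf, 2,6-lutidine, or by trapping the lithium alkoxide in the same flask) to the tert-butyldimethylsilyl ether F5, freed of both triethylsilyl groups (PPTS, MeOH) to the diol F6, and oxidised with Dess–Martin periodinane to 10.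

3. Step 16.
 - What may go wrong: the trisubstituted C2=C3 alkene may isomerise from Z to E under palladium; the free acid may protodestannylate the stannane; tin carboxylate formation may slow transmetalation.
 - Fallback, from 19 back to 23, bypassing the stannane: 22 is esterified with 2-(trimethylsilyl)ethanol (DCC, DMAP) to 2-(trimethylsilyl)ethyl (Z)-3-iodobut-2-enoate F7. Sonogashira coupling with 19 (PdCl2(PPh3)2, CuI, Et3N) gives the (Z)-enyne ester F8. Ruthenium-catalysed trans-hydrosilylation ([Cp*Ru(MeCN)3]PF6, BnMe2SiH) gives the vinylsilane F9. Fluoride (TBAF, THF) then removes the vinylic silicon with retention, leaving the 4E alkene, together with the 2-(trimethylsilyl)ethyl ester, which returns the route to 23.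

**Further compounds**

F1 | step 7 | ent-11, (4R,5S)-4-[(tert-butyldimethylsilyl)oxy]-3,5-dimethyl-5-(2-oxopropyl)-4-[(trimethylsilyl)ethynyl]cyclohex-2-en-1-one | CC(=O)C[C@@]1(C)CC(=O)C=C(C)[C@@]1(O[Si](C)(C)C(C)(C)C)C#C[Si](C)(C)C
F2 | step 6 | (Z)-4-iodopent-3-en-2-ol | C/C(I)=C/C(C)O
F3 | step 6 | triethyl{[(Z)-4-iodopent-3-en-2-yl]oxy}silane | C/C(I)=C/C(C)O[Si](CC)(CC)CC
F4 | step 6 | (3Z,6Z)-4,6-dimethyl-2,8-bis[(triethylsilyl)oxy]-5-[(trimethylsilyl)ethynyl]nona-3,6-dien-5-ol | CC(O[Si](CC)(CC)CC)/C=C(C)\C(O)(C#C[Si](C)(C)C)/C(C)=C\C(C)O[Si](CC)(CC)CC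
F5 | step 6 | (3Z,6Z)-5-[(tert-butyldimethylsilyl)oxy]-4,6-dimethyl-2,8-bis[(triethylsilyl)oxy]-5-[(trimethylsilyl)ethynyl]nona-3,6-diene | CC(O[Si](CC)(CC)CC)/C=C(C)\C(O[Si](C)(C)C(C)(C)C)(C#C[Si](C)(C)C)/C(C)=C\C(C)O[Si](CC)(CC)CC
F6 | step 6 | (3Z,6Z)-5-[(tert-butyldimethylsilyl)oxy]-4,6-dimethyl-5-[(trimethylsilyl)ethynyl]nona-3,6-diene-2,8-diol | CC(O)/C=C(C)\C(O[Si](C)(C)C(C)(C)C)(C#C[Si](C)(C)C)/C(C)=C\C(C)O
F7 | step 16 | 2-(trimethylsilyl)ethyl (Z)-3-iodobut-2-enoate | C/C(I)=C/C(=O)OCC[Si](C)(C)C
F8 | step 16 | (Z)-enyne ester: 2-(trimethylsilyl)ethyl (2Z)-5-[(8S,9S)-8-hydroxy-9-({[(3R)-3-hydroxy-5-methoxy-3-methyl-5-oxopentanoyl]oxy}methyl)-7,9-dimethyl-1,4-dioxaspiro[4.5]dec-6-en-8-yl]-3-methylpent-2-en-4-ynoate | COC(=O)C[C@@](C)(O)CC(=O)OC[C@]1(C)CC2(OCCO2)C=C(C)[C@]1(O)C#C/C(C)=C\C(=O)OCC[Si](C)(C)C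
F9 | step 16 | vinylsilane from trans addition of BnMe2SiH to F8 (silicon on C4, hydrogen on C5, mutually trans) | COC(=O)C[C@@](C)(O)CC(=O)OC[C@]1(C)CC2(OCCO2)C=C(C)[C@]1(O)/C=C(/C(C)=C\C(=O)OCC[Si](C)(C)C)[Si](C)(C)Cc1ccccc1
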